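**Retrosynthetic overview**

1. Ring numbering used throughout: O1, C2 (aryl), C3 (bears C9H2OH), C4 (bears the aroyl carbon C7'), C5 (CH2); the target is (2S,3R,4S), all trans. Last disconnections: the two O-benzyl groups, then the C4–H/C5–H pair (1,4-reduction of a 2,3-dihydrofuran, C4 being set thermodynamically α to the ketone).
2. Key disconnection: O1–C5 and C2–C3 together, a formal [3+2] of the aldehyde C=O of 9 with the C3–C4–C5 unit of enaminone imide 8 (auxiliary-controlled aldol, then ring closure with loss of dimethylamine). This forms the only new ring, the oxolane, as its 2,3-dihydro form.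
3. Enabling feature: in the oxolane ring C3 is α to the carboxyl-level carbon C9 and C5 is β to the aryl ketone C7'=O on C4, so C3–C4–C5 is a latent 1,3-dipole: an enolisable C3 and, at the formyl oxidation level, a vinylogous-amide carbon C5.
4. The extra C4=C5 unsaturation is temporary: it masks the ketone as a vinylogous ester while the auxiliary is reduced off (C9 to CH2OH), and is then removed by hydride addition to C5.
5. 8 comes from aryl bromide 1 and succinic anhydride (C7'–C4–C3–C9), oxazolidinone 5 and DMF-DMA (C5).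

Key step: step 4

Remark: 1 and 9 are taken as commercial, and the 3,4-trans arrangement (aroyl trans to CH2OH, all three ring substituents mutually trans) is taken to be the thermodynamic one at C4.

**Route**

Step 1
Reactants: 1 2-(benzyloxy)-4-bromo-1-methoxybenzene; 2 succinic anhydride
Product: 4 4-[3-(benzyloxy)-4-methoxyphenyl]-4-oxobutanoic acid, via arylmagnesium bromide 3 (not isolated)
Conditions: Mg, I2 (cat.), THF, 45 °C; then added to 2 (1.5 equiv) in THF, −78 → 0 °C; aq. HCl
Reagents that add atoms: none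
Why: Grignard acylation of a cyclic anhydride: inverse addition of the aryl Grignard reagent 3 to excess anhydride at low temperature should stop at the magnesium keto-carboxylate, which resists a second addition; no stereocentre is formed.

Step 2
Reactants: 4 4-[3-(benzyloxy)-4-methoxyphenyl]-4-oxobutanoic acid; 5 (S)-4-benzyl-1,3-oxazolidin-2-one
Product: 7 (S)-4-benzyl-3-{4-[3-(benzyloxy)-4-methoxyphenyl]-4-oxobutanoyl}-1,3-oxazolidin-2-one, via mixed pivalic anhydride 6 (not isolated)
Conditions: PivCl, Et3N, THF, −20 °C; then LiCl, 5, −20 → 23 °C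
Reagents that add atoms: none
Why: N-acylation of the oxazolidinone through the mixed pivalic anhydride with LiCl/Et3N activation (standard auxiliary loading), which should tolerate the aryl ketone; no new stereocentre.

Step 3
Reactants: 7 (S)-4-benzyl-3-{4-[3-(benzyloxy)-4-methoxyphenyl]-4-oxobutanoyl}-1,3-oxazolidin-2-one
Product: 8 (S)-4-benzyl-3-{(3E)-3-[3-(benzyloxy)-4-methoxybenzoyl]-4-(dimethylamino)but-3-enoyl}-1,3-oxazolidin-2-one
Conditions: DMF-DMA (3 equiv), toluene, 85 °C
Reagents that add atoms: N,N-dimethylformamide dimethyl acetal, COC(OC)N(C)C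
Why: Aminomethylenation (enaminone formation) of an aryl alkyl ketone with DMF-DMA at its α-CH2 (C4), expected to be much faster than at the imide α-CH2; it installs C5 at the formyl oxidation level and leaves C3 as the only enolisable position; no stereocentre.

Step 4
Reactants: 8 (S)-4-benzyl-3-{(3E)-3-[3-(benzyloxy)-4-methoxybenzoyl]-4-(dimethylamino)but-3-enoyl}-1,3-oxazolidin-2-one; 9 3-(benzyloxy)-4-methoxybenzaldehyde
Product: 12 (S)-4-benzyl-3-{(2S,3S)-2-[3-(benzyloxy)-4-methoxyphenyl]-4-[3-(benzyloxy)-4-methoxybenzoyl]-2,3-dihydrofuran-3-carbonyl}-1,3-oxazolidin-2-one, via boron dienolate 10 (not isolated), via syn-aldol 11 (not isolated)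
Conditions: Bu2BOTf (2.2 equiv), i-Pr2NEt (2.6 equiv), CH2Cl2, −78 → 0 °C; 9 (1.3 equiv), −78 → 0 °C; then MeOH, AcOH (excess), 0 → 23 °C
Reagents that add atoms: none
Why: Proposed new method: soft enolisation of the imide (C3–H is the only enolisable C–H because C4 is fully substituted) should give the Z-boron dienolate 10, which adds through C3 to the aldehyde in a closed Zimmerman–Traxler chair to give the Evans syn-aldol 11 (C2–C3 bond); on methanolysis and protonation the β-amino enone becomes a vinylogous iminium ion, the new hydroxyl adds to C5 and dimethylamine is expelled and held as its acetate (O1–C5 bond). The closest known reaction types are the α-selective Evans syn-aldol of dienolates from unsaturated N-acyloxazolidinones and the acid-mediated cyclisation of hydroxy enaminones to cyclic β-alkoxy enones (chromone and dihydropyranone syntheses); their union in one flask on this substrate class is new. The oxolane ring is closed by 5-exo-trig attack of oxygen on the C5=N bond of the vinylogous iminium ion, followed by β-elimination of the amine. C2 and C3 are both set by the (S)-benzyl auxiliary through the Z-enolate chair (syn, 2S,3S), which places the aryl group and the acyl group trans on the ring; no other stereocentre is formed. The step needs α- over γ-attack of the dienolate, secured by the cyclic boron transition state, and ring closure at C5 instead of at the ketone carbon, secured because the carbonyl of a vinylogous amide is unreactive while protonation makes C5 the electrophile. Only a weak acid is used so that the electron-rich benzylic C2–O1 bond should not ionise.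

Step 5
Reactants: 12 (S)-4-benzyl-3-{(2S,3S)-2-[3-(benzyloxy)-4-methoxyphenyl]-4-[3-(benzyloxy)-4-methoxybenzoyl]-2,3-dihydrofuran-3-carbonyl}-1,3-oxazolidin-2-one
Product: 13 [(2S,3R)-2-[3-(benzyloxy)-4-methoxyphenyl]-3-(hydroxymethyl)-2,3-dihydrofuran-4-yl][3-(benzyloxy)-4-methoxyphenyl]methanone
Conditions: NaBH4, THF/H2O (4:1), 0 °C
Reagents that add atoms: none
Why: Reductive cleavage of an N-acyloxazolidinone with NaBH4 in wet THF (known auxiliary removal): the imide carbonyl is the most electrophilic one, while the aryl ketone is deactivated as a vinylogous ester by the ring oxygen on C5 and should survive; C2 and C3 are untouched (the C3 descriptor changes from S to R only through the priority change at C9) and C3 loses its acidity.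

Step 6
Reactants: 13 [(2S,3R)-2-[3-(benzyloxy)-4-methoxyphenyl]-3-(hydroxymethyl)-2,3-dihydrofuran-4-yl][3-(benzyloxy)-4-methoxyphenyl]methanone
Product: 15 [(2S,3R,4S)-2-[3-(benzyloxy)-4-methoxyphenyl]-3-(hydroxymethyl)tetrahydrofuran-4-yl][3-(benzyloxy)-4-methoxyphenyl]methanone, via dilithium enolate 14 (not isolated)
Conditions: LiBH(s-Bu)3 (2.3 equiv), THF, −78 °C; AcOH, −78 °C; then K2CO3, MeOH, 23 °C
Reagents that add atoms: none
Why: Conjugate reduction of a β-alkoxy enone with a hindered trialkylborohydride (as for dihydropyranones to tetrahydropyranones): after deprotonation of the alcohol, hydride adds to C5, and protonation of enolate 14 followed by base equilibration α to the ketone should set C4 as the 3,4-trans (4S) epimer, the all-trans arrangement; ring opening by β-elimination is the reverse of a 5-endo-trig closure and should be slow.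

Step 7
Reactants: 15 [(2S,3R,4S)-2-[3-(benzyloxy)-4-methoxyphenyl]-3-(hydroxymethyl)tetrahydrofuran-4-yl][3-(benzyloxy)-4-methoxyphenyl]methanone
Product: 16 [(2S,3R,4S)-2-(3-hydroxy-4-methoxyphenyl)-3-(hydroxymethyl)tetrahydrofuran-4-yl](3-hydroxy-4-methoxyphenyl)methanone
Conditions: H2 (1 atm), Pd/C (10%), EtOAc/MeOH, 23 °C
Reagents that add atoms: none
Why: Hydrogenolysis of the two aryl benzyl ethers over Pd/C under neutral conditions at 1 atm, under which the aryl ketone and the ring benzylic C2–O1 bond should react much more slowly; no stereocentre is affected.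

**Compound list**

1 | 2-(benzyloxy)-4-bromo-1-methoxybenzene | COc1ccc(Br)cc1OCc1ccccc1 | starting material
2 | succinic anhydride | O=C1CCC(=O)O1 | starting material
3 | [3-(benzyloxy)-4-methoxyphenyl]magnesium bromide | COc1ccc([Mg]Br)cc1OCc1ccccc1 | intermediate
4 | 4-[3-(benzyloxy)-4-methoxyphenyl]-4-oxobutanoic acid | COc1ccc(C(=O)CCC(=O)O)cc1OCc1ccccc1 | intermediate
5 | (S)-4-benzyl-1,3-oxazolidin-2-one | O=C1N[C@@H](Cc2ccccc2)CO1 | starting material
6 | 4-[3-(benzyloxy)-4-methoxyphenyl]-4-oxobutanoic pivalic anhydride | COc1ccc(C(=O)CCC(=O)OC(=O)C(C)(C)C)cc1OCc1ccccc1 | intermediate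
7 | (S)-4-benzyl-3-{4-[3-(benzyloxy)-4-methoxyphenyl]-4-oxobutanoyl}-1,3-oxazolidin-2-one | COc1ccc(C(=O)CCC(=O)N2C(=O)OC[C@@H]2Cc2ccccc2)cc1OCc1ccccc1 | intermediate
8 | (S)-4-benzyl-3-{(3E)-3-[3-(benzyloxy)-4-methoxybenzoyl]-4-(dimethylamino)but-3-enoyl}-1,3-oxazolidin-2-one | COc1ccc(C(=O)/C(CC(=O)N2C(=O)OC[C@@H]2Cc2ccccc2)=C/N(C)C)cc1OCc1ccccc1 | intermediate
9 | 3-(benzyloxy)-4-methoxybenzaldehyde | COc1ccc(C=O)cc1OCc1ccccc1 | starting material
10 | Z-dibutylboron dienolate of 8 (boron on the imide enolate oxygen) | CCCCB(CCCC)O/C(=C\C(=C/N(C)C)C(=O)c1ccc(OC)c(OCc2ccccc2)c1)N1C(=O)OC[C@@H]1Cc1ccccc1 | intermediate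
11 | (S)-4-benzyl-3-{(2S,3E)-2-[(S)-[3-(benzyloxy)-4-methoxyphenyl](hydroxy)methyl]-3-[3-(benzyloxy)-4-methoxybenzoyl]-4-(dimethylamino)but-3-enoyl}-1,3-oxazolidin-2-one (syn-aldol, released from its boron aldolate by methanolysis) | O=C(N1C(=O)OC[C@@H]1Cc1ccccc1)[C@H]([C@H](O)c1ccc(OC)c(OCc2ccccc2)c1)/C(=C\N(C)C)C(=O)c1ccc(OC)c(OCc2ccccc2)c1 | intermediate
12 | (S)-4-benzyl-3-{(2S,3S)-2-[3-(benzyloxy)-4-methoxyphenyl]-4-[3-(benzyloxy)-4-methoxybenzoyl]-2,3-dihydrofuran-3-carbonyl}-1,3-oxazolidin-2-one | O=C(N1C(=O)OC[C@@H]1Cc1ccccc1)[C@@H]1[C@@H](c2ccc(OC)c(OCc3ccccc3)c2)OC=C1C(=O)c1ccc(OC)c(OCc2ccccc2)c1 | intermediate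
13 | [(2S,3R)-2-[3-(benzyloxy)-4-methoxyphenyl]-3-(hydroxymethyl)-2,3-dihydrofuran-4-yl][3-(benzyloxy)-4-methoxyphenyl]methanone | OC[C@@H]1[C@@H](c2ccc(OC)c(OCc3ccccc3)c2)OC=C1C(=O)c1ccc(OC)c(OCc2ccccc2)c1 | intermediate
14 | dilithium salt from hydride addition to C5 of 13 (C9 alkoxide, C4=C7' enolate) | [Li+].[Li+].[O-]C[C@@H]1[C@@H](c2ccc(OC)c(OCc3ccccc3)c2)OCC1=C([O-])c1ccc(OC)c(OCc2ccccc2)c1 | intermediate
15 | [(2S,3R,4S)-2-[3-(benzyloxy)-4-methoxyphenyl]-3-(hydroxymethyl)tetrahydrofuran-4-yl][3-(benzyloxy)-4-methoxyphenyl]methanone | COc1ccc(C(=O)[C@@H]2CO[C@H](c3ccc(OC)c(OCc4ccccc4)c3)[C@H]2CO)cc1OCc1ccccc1 | intermediate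
16 | [(2S,3R,4S)-2-(3-hydroxy-4-methoxyphenyl)-3-(hydroxymethyl)tetrahydrofuran-4-yl](3-hydroxy-4-methoxyphenyl)methanone (CNP0234761.1) | COc1ccc(C(=O)[C@@H]2CO[C@H](c3ccc(OC)c(O)c3)[C@H]2CO)cc1O | target

**Step count**

Total steps: 7. Longest linear sequence: 7 steps (1 → 4 → 7 → 8 → 12 → 13 → 15 → 16).

**Steps most likely to fail**

Step 4 (Proposed new method). The boron dienolate may attack the boron-activated enaminone of a second molecule instead of the aldehyde, the nitrogen-to-oxygen exchange may stall at the open aldol, or the acid may ionise the electron-rich benzylic C2–O1 bond with loss of the C2 configuration. The fallback uses known reactions only, sets out from 5 and 9 and comes back at 15. 5 is N-acylated with but-3-enoic acid (PivCl, Et3N, LiCl) to the but-3-enoyl imide F1. Its Bu2BOTf/i-Pr2NEt syn-aldol reaction with 9 gives the α-vinyl aldol F2 with the same (S,S) sense. A 5-endo iodoetherification (I2, NaHCO3, MeCN) closes O1–C5 and gives the 4-iodo-oxolane F3. Nickel-catalysed reductive acylation of this secondary iodide with commercial 3-(benzyloxy)-4-methoxybenzoic acid (NiCl2·glyme, 4,4'-di-tert-butyl-2,2'-bipyridine, Zn, MgCl2, Boc2O, DMA) gives the keto imide F4. LiBH4 reduces imide and ketone to the diol F5, and MnO2 re-oxidises only the benzylic carbinol, which after K2CO3/MeOH equilibration at C4 gives 15.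

Step 6. Hydride may be delivered to the ketone carbonyl (1,2) instead of to C5, or the enolate may open the ring by β-elimination. The fallback goes from 13 to 15 without new compounds: heterogeneous hydrogenation of the C4=C5 bond over Rh/Al2O3 (H2, EtOAc), which should saturate the enol ether double bond with little benzylic C–O hydrogenolysis, followed by the same K2CO3/MeOH equilibration at C4.

Step 3. Aminomethylenation may occur at the imide α-carbon (C3) instead of the ketone α-carbon (C4), or the liberated methanol may cleave the imide. The fallback sets out from 5 and comes back at 12. 5 is N-acylated with pent-4-enoyl chloride (n-BuLi, THF) to the pentenoyl imide F6, and ozonolysis (O3, CH2Cl2, −78 °C; Me2S) gives the aldehyde F7. Condensation with morpholine (MgSO4) gives the enamine F8. Carbon acylation of F8 with the acid chloride F9 (made from commercial 3-(benzyloxy)-4-methoxybenzoic acid and oxalyl chloride) in the presence of Et3N gives the morpholino enaminone F10, with the aroyl group unambiguously on C4. F10 is taken through step 4 in place of 8, morpholine leaving instead of dimethylamine, and gives 12.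

**Further compounds**

F1 | step 4 | (S)-4-benzyl-3-(but-3-enoyl)-1,3-oxazolidin-2-one | C=CCC(=O)N1C(=O)OC[C@@H]1Cc1ccccc1
F2 | step 4 | (S)-4-benzyl-3-{(2S)-2-[(S)-[3-(benzyloxy)-4-methoxyphenyl](hydroxy)methyl]but-3-enoyl}-1,3-oxazolidin-2-one | C=C[C@@H]([C@H](O)c1ccc(OC)c(OCc2ccccc2)c1)C(=O)N1C(=O)OC[C@@H]1Cc1ccccc1
F3 | step 4 | (S)-4-benzyl-3-{(2S,3S,4S)-2-[3-(benzyloxy)-4-methoxyphenyl]-4-iodotetrahydrofuran-3-carbonyl}-1,3-oxazolidin-2-one (3,4-trans epimer shown) | O=C(N1C(=O)OC[C@@H]1Cc1ccccc1)[C@@H]1[C@@H](c2ccc(OC)c(OCc3ccccc3)c2)OC[C@H]1I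
F4 | step 4 | (S)-4-benzyl-3-{(2S,3S,4S)-2-[3-(benzyloxy)-4-methoxyphenyl]-4-[3-(benzyloxy)-4-methoxybenzoyl]tetrahydrofuran-3-carbonyl}-1,3-oxazolidin-2-one | O=C(N1C(=O)OC[C@@H]1Cc1ccccc1)[C@@H]1[C@@H](c2ccc(OC)c(OCc3ccccc3)c2)OC[C@H]1C(=O)c1ccc(OC)c(OCc2ccccc2)c1
F5 | step 4 | [(2S,3R,4S)-2-[3-(benzyloxy)-4-methoxyphenyl]-3-(hydroxymethyl)tetrahydrofuran-4-yl][3-(benzyloxy)-4-methoxyphenyl]methanol (both carbinol epimers) | OC[C@@H]1[C@@H](c2ccc(OC)c(OCc3ccccc3)c2)OC[C@H]1C(O)c1ccc(OC)c(OCc2ccccc2)c1
F0 | step 6 | none | none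
F6 | step 3 | (S)-4-benzyl-3-(pent-4-enoyl)-1,3-oxazolidin-2-one | C=CCCC(=O)N1C(=O)OC[C@@H]1Cc1ccccc1
F7 | step 3 | (S)-4-benzyl-3-(4-oxobutanoyl)-1,3-oxazolidin-2-one | O=CCCC(=O)N1C(=O)OC[C@@H]1Cc1ccccc1
F8 | step 3 | (S)-4-benzyl-3-[(3E)-4-(morpholin-4-yl)but-3-enoyl]-1,3-oxazolidin-2-one | O=C(C/C=C/N1CCOCC1)N1C(=O)OC[C@@H]1Cc1ccccc1
F9 | step 3 | 3-(benzyloxy)-4-methoxybenzoyl chloride | COc1ccc(C(=O)Cl)cc1OCc1ccccc1
F10 | step 3 | (S)-4-benzyl-3-{(3E)-3-[3-(benzyloxy)-4-methoxybenzoyl]-4-(morpholin-4-yl)but-3-enoyl}-1,3-oxazolidin-2-one | COc1ccc(C(=O)/C(CC(=O)N2C(=O)OC[C@@H]2Cc2ccccc2)=C/N2CCOCC2)cc1OCc1ccccc1
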